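## Retrosynthetic overview

1. Succinimide (the only ring made in the route): closed last through the N–C16 bond, a primary amide nitrogen displacing the oxazolidinone of an N-acyl imide.
2. C12–C13 and both side-chain stereocentres: Evans syn-aldol of a C12 aldehyde with an (R)-benzyloxazolidinone succinamide.
3. Aldehyde and 8(17)-alkene: from the sclareolide lactone by Weinreb aminolysis, anti-elimination of the 8α-OH and DIBAL reduction.
4. Key bond C6–O: C6–H oxygenation of 2α-chlorosclareolide, with the chloride and the lactone switching off the other sites, then α-face hydride to give 6β-OH.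
5. C2–Cl: radical C–H chlorination of (+)-sclareolide, which supplies rings A/B and C5/C9/C10 intact, so no carbocycle is built.

Assumption: labdane numbering is used (decalin C1–C10, side chain C11–C16, C17 on C8, C18/C19 on C4, C20 on C10), β is the face of the C10 methyl, and the target is taken exactly as the given SMILES: 2α-Cl (equatorial), 6β-OH (axial), 12S, 13R.

## Route

Step 1
Reactants: 1 (+)-sclareolide
Product: 2 2α-chlorosclareolide
Conditions: ArC(O)N(Cl)t-Bu (Ar = 3,5-(CF3)2C6H3, 1.2 equiv), Cs2CO3 (additive), PhH, visible light, 55 °C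
Reagents that add atoms: N-chloro-N-tert-butyl-3,5-bis(trifluoromethyl)benzamide, CC(C)(C)N(Cl)C(=O)c1cc(cc(c1)C(F)(F)F)C(F)(F)F
Why: Amidyl-radical C–H chlorination takes the most accessible, electron-rich ring-A methylene (C2, remote from the lactone), and the C2 radical accepts Cl from the α-face opposite the axial C19/C20 methyls, giving the equatorial 2α-chloride.

Step 2
Reactants: 2 2α-chlorosclareolide
Product: 4 2α-chloro-6β-hydroxysclareolide, via 2α-chloro-6-oxosclareolide 3 (not isolated)
Conditions: TFDO (0.4 M in CF3COCH3, 3.5 equiv, portions), CH2Cl2, −20 → 0 °C, dark; evaporate; NaBH4, CeCl3·7H2O, MeOH, −40 °C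
Reagents that add atoms: methyl(trifluoromethyl)dioxirane (TFDO), CC1(OO1)C(F)(F)F
Why: Proposed new method: undirected dioxirane oxygenation steered to C6 of a drimane lactone by a C2 chloride used as an electronic blocking group. TFDO inserts oxygen through an electrophilic, concerted transition state, so the α-chloro C2–H and the β-chloro methylenes C1/C3 are switched off inductively, C7/C9/C11 are switched off by the lactone, and C5–H is buried between two quaternary carbons; the equatorial 6α-H is left as the most electron-rich C–H and is further activated by strain release, since flattening C6 relieves the compression of the 6β-H against the C17, C19 and C20 methyls. Excess reagent oxidises the 6α-carbinol on to ketone 3, which is not isolated because a β-acyloxy ketone can lose the lactone by E1cB; Luche hydride delivery from the open α-face then gives the axial 6β-alcohol, as with 6-oxo-5α-steroids. Closest known reaction type: TFDO and Fe/Mn(PDP) ketonisation of the C2/C3 methylenes of sclareolide itself, which has not been shown at C6 or on a halogenated drimane.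

Step 3
Reactants: 4 2α-chloro-6β-hydroxysclareolide
Product: 5 2α-chloro-6β,8α-dihydroxy-13,14,15,16-tetranorlabdan-12-oic acid N-methoxy-N-methylamide
Conditions: MeNH(OMe)·HCl (5 equiv), AlMe3 (5 equiv), CH2Cl2, 0 °C → rt; Rochelle salt; used crude
Reagents that add atoms: N,O-dimethylhydroxylamine hydrochloride, CNOC.Cl
Why: Weinreb aminolysis of the lactone by the aluminium amide is driven by the strong Al–O bond to the released tertiary alkoxide and touches no stereocentre.

Step 4
Reactants: 5 2α-chloro-6β,8α-dihydroxy-13,14,15,16-tetranorlabdan-12-oic acid N-methoxy-N-methylamide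
Product: 6 2α-chloro-6β-hydroxy-13,14,15,16-tetranorlabd-8(17)-en-12-oic acid N-methoxy-N-methylamide
Conditions: SOCl2 (2 equiv), pyridine (6 equiv), CH2Cl2, −78 °C, 30 min; cold sat. NaHCO3
Reagents that add atoms: none
Why: E2 elimination of the equatorial tertiary 8α-chlorosulfite can only use the antiperiplanar hydrogens of the axial C17 methyl, so the exocyclic alkene forms, while any chlorosulfite on the triply flanked secondary 6β-OH does not eliminate at −78 °C and is hydrolysed back on quench.

Step 5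
Reactants: 6 2α-chloro-6β-hydroxy-13,14,15,16-tetranorlabd-8(17)-en-12-oic acid N-methoxy-N-methylamide
Product: 7 2α-chloro-6β-hydroxy-13,14,15,16-tetranorlabd-8(17)-en-12-al
Conditions: DIBAL-H (3 equiv), THF, −78 °C; Rochelle salt
Reagents that add atoms: none
Why: Weinreb amide reduction stops at the aldehyde because the chelated tetrahedral aluminium intermediate survives until work-up; the alkene and the chloride are inert.

Step 6
Reactants: 8 (R)-4-benzyloxazolidin-2-one; 9 succinic anhydride
Product: 10 4-[(4R)-4-benzyl-2-oxooxazolidin-3-yl]-4-oxobutanoic acid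
Conditions: Et3N, LiCl, DMAP (cat.), THF, 0 °C → rt; 1 M HCl work-up
Reagents that add atoms: none
Why: Soft (LiCl/Et3N) N-acylation of the oxazolidinone by ring-opening of the cyclic anhydride gives the half-imide acid directly.

Step 7
Reactants: 10 4-[(4R)-4-benzyl-2-oxooxazolidin-3-yl]-4-oxobutanoic acid
Product: 12 4-[(4R)-4-benzyl-2-oxooxazolidin-3-yl]-4-oxobutanamide, via isobutyl carbonic mixed anhydride 11 (not isolated)
Conditions: i-BuOCOCl, N-methylmorpholine, THF, −15 °C; then NH3 (0.5 M in dioxane, 1.2 equiv), −15 → 0 °C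
Reagents that add atoms: ammonia, N
Why: Mixed-anhydride amidation works because the carbonic anhydride is far more electrophilic than the N-acyl imide at −15 °C, so ammonia acylates only there.

Step 8
Reactants: 12 4-[(4R)-4-benzyl-2-oxooxazolidin-3-yl]-4-oxobutanamide; 7 2α-chloro-6β-hydroxy-13,14,15,16-tetranorlabd-8(17)-en-12-al
Product: 14 (12S,13R)-2α-chloro-6β,12-dihydroxylabd-8(17)-ene-15,16-dioic acid 15-amide 16-[(4R)-4-benzyl-2-oxooxazolidin-3-yl]imide, via Z-dibutylboron enolate of the imide 13 (not isolated)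
Conditions: 12 (2 equiv), Bu2BOTf (2.2 equiv per 12), i-Pr2NEt (2.6 equiv per 12), CH2Cl2, −78 → 0 °C; then 7, −78 → 0 °C; pH 7 buffer, MeOH, 30% H2O2, 0 °C
Reagents that add atoms: none
Why: Evans syn-aldol through the chelated Z-boron enolate and a Zimmerman–Traxler chair, in which the (R)-benzyl auxiliary sets C13 as R and C12 as S (the 2R,3S "Evans syn" pattern); the primary amide is only transiently borylated and the hindered 6β-OH stays out of the reaction.

Step 9
Reactants: 14 (12S,13R)-2α-chloro-6β,12-dihydroxylabd-8(17)-ene-15,16-dioic acid 15-amide 16-[(4R)-4-benzyl-2-oxooxazolidin-3-yl]imide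
Product: 15 haterumaimide F
Conditions: DBU (1.2 equiv), CH2Cl2, 0 °C → rt; aq. NH4Cl
Reagents that add atoms: none
Why: Base-promoted 5-exo-trig N-acylation of the primary amide on the exocyclic imide carbonyl expels the oxazolidinone and closes the succinimide, whose acidic N–H then buffers the medium so that C13 is not epimerised and no retro-aldol occurs.

## Compound list

1 | (+)-sclareolide, (3aR,5aS,9aS,9bR)-3a,6,6,9a-tetramethyldecahydronaphtho[2,1-b]furan-2(1H)-one | C[C@@]12CC[C@H]3C(C)(C)CCC[C@]3(C)[C@H]1CC(=O)O2 | starting material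
2 | 2α-chlorosclareolide | C[C@@]12CC[C@H]3C(C)(C)C[C@H](Cl)C[C@]3(C)[C@H]1CC(=O)O2 | intermediate
3 | 2α-chloro-6-oxosclareolide | C[C@@]12CC(=O)[C@H]3C(C)(C)C[C@H](Cl)C[C@]3(C)[C@H]1CC(=O)O2 | intermediate (not isolated)
4 | 2α-chloro-6β-hydroxysclareolide | C[C@@]12C[C@@H](O)[C@H]3C(C)(C)C[C@H](Cl)C[C@]3(C)[C@H]1CC(=O)O2 | intermediate
5 | 2α-chloro-6β,8α-dihydroxy-13,14,15,16-tetranorlabdan-12-oic acid N-methoxy-N-methylamide | C[C@@]1(O)C[C@@H](O)[C@H]2C(C)(C)C[C@H](Cl)C[C@]2(C)[C@H]1CC(=O)N(C)OC | intermediate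
6 | 2α-chloro-6β-hydroxy-13,14,15,16-tetranorlabd-8(17)-en-12-oic acid N-methoxy-N-methylamide | C=C1C[C@@H](O)[C@H]2C(C)(C)C[C@H](Cl)C[C@]2(C)[C@H]1CC(=O)N(C)OC | intermediate
7 | 2α-chloro-6β-hydroxy-13,14,15,16-tetranorlabd-8(17)-en-12-al | C=C1C[C@@H](O)[C@H]2C(C)(C)C[C@H](Cl)C[C@]2(C)[C@H]1CC=O | intermediate
8 | (R)-4-benzyloxazolidin-2-one | O=C1N[C@H](Cc2ccccc2)CO1 | starting material
9 | succinic anhydride | O=C1CCC(=O)O1 | starting material
10 | 4-[(4R)-4-benzyl-2-oxooxazolidin-3-yl]-4-oxobutanoic acid | OC(=O)CCC(=O)N1[C@H](Cc2ccccc2)COC1=O | intermediate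
11 | isobutyl carbonic mixed anhydride of 10 | CC(C)COC(=O)OC(=O)CCC(=O)N1[C@H](Cc2ccccc2)COC1=O | intermediate (not isolated)
12 | 4-[(4R)-4-benzyl-2-oxooxazolidin-3-yl]-4-oxobutanamide | NC(=O)CCC(=O)N1[C@H](Cc2ccccc2)COC1=O | intermediate
13 | Z-dibutylboron enolate of 12 | NC(=O)C/C=C(\OB(CCCC)CCCC)N1[C@H](Cc2ccccc2)COC1=O | intermediate (not isolated)
14 | (12S,13R)-2α-chloro-6β,12-dihydroxylabd-8(17)-ene-15,16-dioic acid 15-amide 16-[(4R)-4-benzyl-2-oxooxazolidin-3-yl]imide | C=C1C[C@@H](O)[C@H]2C(C)(C)C[C@H](Cl)C[C@]2(C)[C@H]1C[C@H](O)[C@@H](CC(N)=O)C(=O)N1[C@H](Cc2ccccc2)COC1=O | intermediate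
15 | haterumaimide F, (12S,13R)-2α-chloro-6β,12-dihydroxylabd-8(17)-ene-15,16-dicarboximide | C=C1C[C@@H](O)[C@H]2C(C)(C)C[C@H](Cl)C[C@]2(C)[C@H]1C[C@H](O)[C@H]1CC(=O)NC1=O | target

## Step count and risks

Total steps: 9 (steps 1–5, 8 and 9 on the main line; steps 6 and 7 for the aldol donor).
Longest linear sequence: 7 steps (1 → 2 → 4 → 5 → 6 → 7 → 14 → 15).

Steps most likely to fail:

**Step 2 (the proposed new C6–H oxygenation).** Site selectivity is unproven. Likely by-products are the C3 ketone and the 5α-alcohol. The oxidation may also stall at the 6α-alcohol, in which case Dess–Martin periodinane is added before the borohydride. Fallback with known chemistry, setting out from 2 and returning at 6: aminolysis of 2 (MeNH(OMe)·HCl, AlMe3) gives the 8α-hydroxy Weinreb amide F1, and SOCl2/pyridine at −78 °C gives the 8(17)-alkene F2. Hydroboration from the α-face (9-BBN, then NaBO3) gives the axial 17-alcohol F3. A Suárez hypoiodite reaction (PhI(OAc)2, I2, hν, cyclohexane) then lets the C17 alkoxyl radical abstract the syn-axial 6β-H (1,5-H transfer) and closes the 6β,17-ether F4, so the C6–O bond is set on the β-face by the tether. AcCl/NaI opens the ether at the primary carbon to the 17-iodo 6β-acetate F5, DBU eliminates HI to the exocyclic alkene acetate F6, and K2CO3/MeOH gives 6.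

**Step 4 (dehydration beside a free 6β-OH).** The secondary alcohol may be sulfinylated and eliminated, and endocyclic alkene isomers may form (separable on AgNO3-silica). Fallback, setting out from 4 and returning at 6: TESOTf/2,6-lutidine gives the 6β-triethylsilyl ether lactone F7, Weinreb aminolysis gives the silyl-protected hydroxy amide F8, SOCl2/pyridine gives the silyl-protected exocyclic alkene F9, and HF·pyridine gives 6.

**Step 8 (boron aldol with a donor carrying a free primary amide).** The amide may consume or misdirect Bu2BOTf, or cyclise early with loss of the auxiliary. Fallback, setting out from 8 and 7 and returning at 14: acylation of 8 with 3-cyanopropanoic acid (PivCl, Et3N, LiCl) gives the nitrile imide F10. Its Z-dibutylboron enolate F11 adds to 7 to give the nitrile syn-aldol adduct F12. Neutral platinum-catalysed nitrile hydration (Ghaffar–Parkins catalyst, EtOH/H2O, 70 °C) then gives the primary amide 14.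

## Further compounds

F1 | step 2 | 2α-chloro-8α-hydroxy-13,14,15,16-tetranorlabdan-12-oic acid N-methoxy-N-methylamide | C[C@@]1(O)CC[C@H]2C(C)(C)C[C@H](Cl)C[C@]2(C)[C@H]1CC(=O)N(C)OC
F2 | step 2 | 2α-chloro-13,14,15,16-tetranorlabd-8(17)-en-12-oic acid N-methoxy-N-methylamide | C=C1CC[C@H]2C(C)(C)C[C@H](Cl)C[C@]2(C)[C@H]1CC(=O)N(C)OC
F3 | step 2 | 2α-chloro-17-hydroxy-8α-H-13,14,15,16-tetranorlabdan-12-oic acid N-methoxy-N-methylamide | OC[C@H]1CC[C@H]2C(C)(C)C[C@H](Cl)C[C@]2(C)[C@H]1CC(=O)N(C)OC
F4 | step 2 | 2α-chloro-6β,17-epoxy-13,14,15,16-tetranorlabdan-12-oic acid N-methoxy-N-methylamide | O1C[C@H]2C[C@@H]1[C@H]3C(C)(C)C[C@H](Cl)C[C@]3(C)[C@H]2CC(=O)N(C)OC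
F5 | step 2 | 6β-acetoxy-2α-chloro-17-iodo-13,14,15,16-tetranorlabdan-12-oic acid N-methoxy-N-methylamide | IC[C@H]1C[C@@H](OC(C)=O)[C@H]2C(C)(C)C[C@H](Cl)C[C@]2(C)[C@H]1CC(=O)N(C)OC
F6 | step 2 | 6β-acetoxy-2α-chloro-13,14,15,16-tetranorlabd-8(17)-en-12-oic acid N-methoxy-N-methylamide | C=C1C[C@@H](OC(C)=O)[C@H]2C(C)(C)C[C@H](Cl)C[C@]2(C)[C@H]1CC(=O)N(C)OC
F7 | step 4 | 2α-chloro-6β-(triethylsilyloxy)sclareolide | C[C@@]12C[C@@H](O[Si](CC)(CC)CC)[C@H]3C(C)(C)C[C@H](Cl)C[C@]3(C)[C@H]1CC(=O)O2
F8 | step 4 | 2α-chloro-8α-hydroxy-6β-(triethylsilyloxy)-13,14,15,16-tetranorlabdan-12-oic acid N-methoxy-N-methylamide | C[C@@]1(O)C[C@@H](O[Si](CC)(CC)CC)[C@H]2C(C)(C)C[C@H](Cl)C[C@]2(C)[C@H]1CC(=O)N(C)OC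
F9 | step 4 | 2α-chloro-6β-(triethylsilyloxy)-13,14,15,16-tetranorlabd-8(17)-en-12-oic acid N-methoxy-N-methylamide | C=C1C[C@@H](O[Si](CC)(CC)CC)[C@H]2C(C)(C)C[C@H](Cl)C[C@]2(C)[C@H]1CC(=O)N(C)OC
F10 | step 8 | (R)-4-benzyl-3-(3-cyanopropanoyl)oxazolidin-2-one | N#CCCC(=O)N1[C@H](Cc2ccccc2)COC1=O
F11 | step 8 | Z-dibutylboron enolate of F10 | N#CC/C=C(\OB(CCCC)CCCC)N1[C@H](Cc2ccccc2)COC1=O
F12 | step 8 | (12S,13R)-2α-chloro-15-nitrilo-6β,12-dihydroxylabd-8(17)-en-16-oic acid (4R)-4-benzyl-2-oxooxazolidin-3-yl imide | C=C1C[C@@H](O)[C@H]2C(C)(C)C[C@H](Cl)C[C@]2(C)[C@H]1C[C@H](O)[C@@H](CC#N)C(=O)N1[C@H](Cc2ccccc2)COC1=O
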